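- The vessel, alpha, holds one reagent per substrate, 1.00 equivalents, and runs for 12 h; delta and theta stand beside it with more reagent.

| flask | substrate | reagent | remark | time |
|---|---|---|---|---|
| Sunday's | 0.50 M | 0.66 M | run made earlier |  |
| Wednesday's | 0.50 M | 2.3 M | run made earlier |  |
| alpha | 0.50 M | 0.500 M |  | 12 h |
| delta | 0.50 M | 0.600 M |  | 12 h |
| theta | 0.50 M | 1.50 M |  | 12 h |

| run | time / h | first product / % | substrate / % |
|---|---|---|---|
| Sunday's | 0.833 | 52.8 | 8.1 |
| Sunday's | 2.00 | 46.8 | 2.0 |
| Sunday's | 4.00 | 43.2 | 0 |
| Sunday's | 6.00 | 40.4 | 0 |
| Wednesday's | 0.833 | 34.0 | 0 |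
| Wednesday's | 2.00 | 11.2 | 0.8 |
| Wednesday's | 4.00 | 4.4 | 1.1 |
| Wednesday's | 6.00 | 0 | 0 |

(standard deviation of a reading: 1 percentage point)

- amount of first product at the end, in percent of the substrate charged, for each flask in turn (alpha, delta, theta)

- On Sunday the substrate reads 8.1% at 0.833 h, so the first product, at 52.8%, is 57.5% of the substrate used, a reading of its selectivity.
- By 6.00 h Sunday's first product has drifted down by a factor 0.765.
- I carry the product of the two, the keep 44.0%: first product finally standing per part of substrate used.
- I put the zero of my scale at one reagent per substrate, with no surplus, and read the keep there, so I expect 44.0% from alpha.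
- Sunday has a surplus of 0.320 equivalents and ends at 40.4%; a straight line between these two points gives delta, with surplus 0.200, 41.7%.
- Don't top up with reagent: at 4.00 h Wednesday's first product reads 4.4%, less than Sunday's 43.2%.
- Theta's surplus of 2.00 is larger than Sunday's and lies off my line, so there I take the forecast's figure.
- The forecast gives alpha 56% and delta 45% for reagent-limited endings, from “the final first product is about 0.55 × (2 − equivalents) × 100”; on alpha it stands higher than my keep.
- For theta the forecast gives 5% by a separate ground, that excess reagent persists there.

    reagent + double product → tris adduct + by-product (k = 0.690 L mol⁻¹ min⁻¹)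
    first product ⇌ isomer of the product (K = 0.320, k = 0.00620 min⁻¹)
    reagent + first product → double product + by-product (k = 0.0140 L mol⁻¹ min⁻¹)
    substrate + reagent → first product + by-product (k = 0.210 L mol⁻¹ min⁻¹)
    substrate ⇌ dormant form (K = 1.50, k = 0.260 min⁻¹)
    substrate + by-product → side product (k = 0.0710 L mol⁻¹ min⁻¹)

- Alpha ends at 43.0%, delta at 41.5% and theta at 4.94%. The keep of 44.0% stands 1.00 percentage point above alpha's figure, and the line from the keep to Sunday's reading gives 41.7% beside delta's 41.5%. In alpha at 12.0 h the side product stands at 28.6%.

(The numbers in the tables stem from a simulated flask with made-up constants, and the scatter is random.)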